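**Retrosynthetic overview**

1. The (3S)-isoflavanone is cut in ring C at O1–C2 and C4–C4a (and O1–C8a), giving a ring-A aryne and a 2-arylacrylic acid that already carries rings B and D.
2. Enabling feature: O1 and the C4 ketone sit on the adjacent ring-A carbons C8a and C4a (a carboxylic acid O–C(=O) unit laid across an aryne bond), C2 is β to C4=O (oxa-Michael retron), and the C5 methoxy group next to C4a steers the aryne addition.
3. C3 is α to the ketone and benzylic, so it is made racemic and set afterwards by transfer hydrogenation with dynamic kinetic resolution, then re-oxidation.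
4. The aryne precursor comes from 5-bromovanillin (Dakin oxidation, retro-Brook rearrangement, triflation); the acid comes from 3',4'-dihydroxyacetophenone (propargyl Claisen, enol triflate carbonylation).
5. Ring order: rings A and B are bought as arenes; ring D is closed in step 7; ring C is closed in step 10.

Key step: step 10

Remark: C3 is the only stereocentre and its descriptor is S. Ring letters: A is the benzo ring of the chromanone, C its pyranone ring, B the benzo ring of the chromene, D its pyran ring.

**Route**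

Step 1
Reactants: 1 5-bromovanillin
Product: 2 2-bromo-6-methoxybenzene-1,4-diol
Conditions: H2O2 (30% aq.), NaOH, H2O/THF, 0 °C → rt, N2; then HCl
Reagents that add atoms: hydrogen peroxide, OO
Why: Dakin oxidation of a para-hydroxybenzaldehyde (hydroperoxide addition, aryl migration to oxygen, formate hydrolysis) should replace the formyl group by the hydroxyl that becomes the C7 oxygen of the target.

Step 2
Reactants: 2 2-bromo-6-methoxybenzene-1,4-diol
Product: 3 [(2-bromo-6-methoxy-1,4-phenylene)bis(oxy)]bis(trimethylsilane)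
Conditions: (Me3Si)2NH, THF, 70 °C; concentrate
Reagents that add atoms: hexamethyldisilazane, C[Si](C)(C)N[Si](C)(C)C
Why: Base-free O-silylation with loss of ammonia should cap both phenols and place on the hindered oxygen the silyl group that later migrates to carbon.

Step 3
Reactants: 3 [(2-bromo-6-methoxy-1,4-phenylene)bis(oxy)]bis(trimethylsilane)
Product: 6 4-hydroxy-2-methoxy-6-(trimethylsilyl)phenyl trifluoromethanesulfonate, via lithium phenoxide 4 (not isolated), via silyl ether triflate 5 (not isolated)
Conditions: n-BuLi, THF, −100 → −78 °C; Tf2O, −100 → −78 °C; then aq. citric acid, THF, rt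
Reagents that add atoms: trifluoromethanesulfonic anhydride, O=S(=O)(OS(=O)(=O)C(F)(F)F)C(F)(F)F
Why: Bromine–lithium exchange next to the silyl ether should trigger the 1,3 O→C silyl shift (retro-Brook rearrangement), the phenoxide is triflated, and the remote aryl silyl ether is hydrolysed on mildly acidic work-up while the C–Si bond, meta to both oxygen donors, should resist protodesilylation.

Step 4
Reactants: 6 4-hydroxy-2-methoxy-6-(trimethylsilyl)phenyl trifluoromethanesulfonate
Product: 7 2-methoxy-4-(methoxymethoxy)-6-(trimethylsilyl)phenyl trifluoromethanesulfonate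
Conditions: MOMCl, i-Pr2NEt, CH2Cl2, 0 °C → rt
Reagents that add atoms: chloromethyl methyl ether, COCCl
Why: Phenol O-alkylation under amine base does not trigger the ortho-silylaryl triflate and installs an acetal that tolerates fluoride at high temperature.

Step 5
Reactants: 8 3',4'-dihydroxyacetophenone; 9 3-chloro-3-methylbut-1-yne
Product: 10 1-[3-hydroxy-4-(2-methylbut-3-yn-2-yloxy)phenyl]ethanone
Conditions: K2CO3 (1.1 equiv), KI (cat.), CuI (cat.), acetone, 60 °C
Reagents that add atoms: none
Why: Copper-assisted O-propargylation with one equivalent of carbonate should occur at the 4-hydroxyl, which is the more acidic phenol because it is para to the acetyl group.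

Step 6
Reactants: 10 1-[3-hydroxy-4-(2-methylbut-3-yn-2-yloxy)phenyl]ethanone
Product: 11 1-[3-(methoxymethoxy)-4-(2-methylbut-3-yn-2-yloxy)phenyl]ethanone
Conditions: MOMCl, i-Pr2NEt, CH2Cl2, 0 °C → rt
Reagents that add atoms: chloromethyl methyl ether, COCCl
Why: Standard methoxymethyl ether formation masks the remaining phenol before the thermal step and for the later aryne step.

Step 7
Reactants: 11 1-[3-(methoxymethoxy)-4-(2-methylbut-3-yn-2-yloxy)phenyl]ethanone
Product: 12 1-[8-(methoxymethoxy)-2,2-dimethyl-2H-chromen-6-yl]ethanone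
Conditions: PhNEt2, 190 °C
Reagents that add atoms: none
Why: Aromatic propargyl Claisen rearrangement to the only free ortho position, followed by enolisation, 1,5-hydrogen shift and oxa-6π electrocyclisation, should close ring D as the 2,2-dimethyl-2H-chromene.

Step 8
Reactants: 12 1-[8-(methoxymethoxy)-2,2-dimethyl-2H-chromen-6-yl]ethanone
Product: 13 1-[8-(methoxymethoxy)-2,2-dimethyl-2H-chromen-6-yl]ethenyl trifluoromethanesulfonate
Conditions: KN(SiMe3)2, THF, −78 °C; PhNTf2, −78 → 0 °C; Et3N-deactivated silica
Reagents that add atoms: N-phenylbis(trifluoromethanesulfonimide), O=S(=O)(N(c1ccccc1)S(=O)(=O)C(F)(F)F)C(F)(F)F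
Why: Deprotonation of the methyl ketone and O-sulfonylation of the potassium enolate should give the 1-arylvinyl triflate.

Step 9
Reactants: 13 1-[8-(methoxymethoxy)-2,2-dimethyl-2H-chromen-6-yl]ethenyl trifluoromethanesulfonate
Product: 14 2-[8-(methoxymethoxy)-2,2-dimethyl-2H-chromen-6-yl]prop-2-enoic acid
Conditions: Pd(OAc)2 (cat.), dppp, CO (1 atm), Et3N, DMF/H2O, rt → 50 °C; citric acid work-up
Reagents that add atoms: carbon monoxide, [C-]#[O+]; water, O
Why: Palladium-catalysed hydroxycarbonylation (oxidative addition of the vinyl triflate to zerovalent palladium, CO insertion, hydrolysis of the acylpalladium species) should give the 2-arylacrylic acid.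

Step 10
Reactants: 7 2-methoxy-4-(methoxymethoxy)-6-(trimethylsilyl)phenyl trifluoromethanesulfonate (1.5 equiv); 14 2-[8-(methoxymethoxy)-2,2-dimethyl-2H-chromen-6-yl]prop-2-enoic acid
Product: 17 rac-5-methoxy-7-(methoxymethoxy)-3-[8-(methoxymethoxy)-2,2-dimethyl-2H-chromen-6-yl]chroman-4-one, via aryne 15 (not isolated), via acylphenoxide 16 (not isolated)
Conditions: CsF (4 equiv), THF, 125 °C, sealed tube
Reagents that add atoms: none
Why: CsF removes the silyl group of 7 and triflate leaves to give aryne 15; the cesium carboxylate of 14 adds through oxygen to the aryne carbon remote from the methoxy group (O1–C8a), the aryl anion ortho to OMe attacks the ester carbonyl and the four-membered alkoxide opens to acylphenoxide 16 (net aryne insertion into the acid C–O bond, C4–C4a), and the phenoxide then adds to the methylene terminus of the 2-aryl enone (O1–C2) before the enolate is protonated. The closest known reaction type is the fluoride-induced insertion of arynes into the C–O bond of α,β-unsaturated carboxylic acids, which gives 4-chromanones directly. Ring C closes by a 6-endo-trig oxa-Michael addition, after a transient 4-exo-trig closure and ring opening that moves the acyl group from oxygen to carbon. The one new stereocentre, C3, comes from unselective protonation of the enolate and is therefore formed racemic; it is labile under these conditions in any case and is set in step 13. The step needs regioselective carboxylate addition to the unsymmetrical aryne, which the C5 methoxy group next to the aryne bond should secure by stabilising the adjacent developing carbanion, and it needs acyl transfer to outrun protonation of the aryl anion, which the aprotic medium, the high temperature and the intramolecular pathway favour.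

Step 11
Reactants: 17 rac-5-methoxy-7-(methoxymethoxy)-3-[8-(methoxymethoxy)-2,2-dimethyl-2H-chromen-6-yl]chroman-4-one
Product: 18 rac-7-hydroxy-3-(8-hydroxy-2,2-dimethyl-2H-chromen-6-yl)-5-methoxychroman-4-one
Conditions: HCl (3 M in MeOH), THF, 45 °C
Reagents that add atoms: none
Why: Acid-catalysed acetal methanolysis removes both methoxymethyl groups while C3 is still racemic, so acid-promoted enolisation costs nothing, and the dimethylchromene tolerates methanolic HCl at this temperature.

Step 12
Reactants: 18 rac-7-hydroxy-3-(8-hydroxy-2,2-dimethyl-2H-chromen-6-yl)-5-methoxychroman-4-one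
Product: 19 rac-7-(tert-butyldimethylsilyloxy)-3-[8-(tert-butyldimethylsilyloxy)-2,2-dimethyl-2H-chromen-6-yl]-5-methoxychroman-4-one
Conditions: TBSCl, imidazole, DMF, rt
Reagents that add atoms: tert-butyldimethylsilyl chloride, CC(C)(C)[Si](C)(C)Cl
Why: Phenol silylation installs groups that can be removed at the end without acid or base strong enough to enolise C3, and that keep the C7 oxygen from forming a para-quinone methide at the C4 carbinol stage.

Step 13
Reactants: 19 rac-7-(tert-butyldimethylsilyloxy)-3-[8-(tert-butyldimethylsilyloxy)-2,2-dimethyl-2H-chromen-6-yl]-5-methoxychroman-4-one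
Product: 20 (3S,4S)-7-(tert-butyldimethylsilyloxy)-3-[8-(tert-butyldimethylsilyloxy)-2,2-dimethyl-2H-chromen-6-yl]-5-methoxychroman-4-ol
Conditions: RuCl[(S,S)-TsDPEN](p-cymene) (3 mol%), HCO2H/Et3N (5:2), EtOAc, 40 °C
Reagents that add atoms: none
Why: Noyori-type asymmetric transfer hydrogenation with dynamic kinetic resolution, in which the C3 epimers interconvert by enolisation under the formate/amine conditions, the (S,S) catalyst should deliver hydride to the C4 face that gives the 4S carbinol (as for 4-chromanone and 1-tetralone) and should reduce faster the epimer that takes hydride anti to the 3-aryl group, so that the cis (3S,4S) alcohol is expected and C3 is set here.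

Step 14
Reactants: 20 (3S,4S)-7-(tert-butyldimethylsilyloxy)-3-[8-(tert-butyldimethylsilyloxy)-2,2-dimethyl-2H-chromen-6-yl]-5-methoxychroman-4-ol
Product: 21 (3S)-7-(tert-butyldimethylsilyloxy)-3-[8-(tert-butyldimethylsilyloxy)-2,2-dimethyl-2H-chromen-6-yl]-5-methoxychroman-4-one
Conditions: Dess–Martin periodinane, CH2Cl2, 0 °C → rt
Reagents that add atoms: none
Why: Dess–Martin oxidation under non-basic conditions removes the auxiliary C4 stereocentre and should leave the C3 configuration from step 13 untouched.

Step 15
Reactants: 21 (3S)-7-(tert-butyldimethylsilyloxy)-3-[8-(tert-butyldimethylsilyloxy)-2,2-dimethyl-2H-chromen-6-yl]-5-methoxychroman-4-one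
Product: 22 (3S)-7-hydroxy-3-(8-hydroxy-2,2-dimethyl-2H-chromen-6-yl)-5-methoxychroman-4-one
Conditions: HF·pyridine, pyridine, THF, 0 °C
Reagents that add atoms: none
Why: Buffered fluoride cleavage of the two aryl silyl ethers at 0 °C should free both phenols without enolising the α-aryl ketone or touching the chromene.

**Compound list**

1 | 5-bromovanillin (3-bromo-4-hydroxy-5-methoxybenzaldehyde) | COc1cc(C=O)cc(Br)c1O | starting material
2 | 2-bromo-6-methoxybenzene-1,4-diol | COc1cc(O)cc(Br)c1O | intermediate
3 | [(2-bromo-6-methoxy-1,4-phenylene)bis(oxy)]bis(trimethylsilane) | COc1cc(O[Si](C)(C)C)cc(Br)c1O[Si](C)(C)C | intermediate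
4 | lithium 2-methoxy-6-(trimethylsilyl)-4-(trimethylsilyloxy)phenolate | COc1cc(O[Si](C)(C)C)cc([Si](C)(C)C)c1[O-].[Li+] | intermediate
5 | 2-methoxy-6-(trimethylsilyl)-4-(trimethylsilyloxy)phenyl trifluoromethanesulfonate | COc1cc(O[Si](C)(C)C)cc([Si](C)(C)C)c1OS(=O)(=O)C(F)(F)F | intermediate
6 | 4-hydroxy-2-methoxy-6-(trimethylsilyl)phenyl trifluoromethanesulfonate | COc1cc(O)cc([Si](C)(C)C)c1OS(=O)(=O)C(F)(F)F | intermediate
7 | 2-methoxy-4-(methoxymethoxy)-6-(trimethylsilyl)phenyl trifluoromethanesulfonate | COCOc1cc(OC)c(OS(=O)(=O)C(F)(F)F)c([Si](C)(C)C)c1 | intermediate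
8 | 3',4'-dihydroxyacetophenone | CC(=O)c1ccc(O)c(O)c1 | starting material
9 | 3-chloro-3-methylbut-1-yne | CC(C)(Cl)C#C | starting material
10 | 1-[3-hydroxy-4-(2-methylbut-3-yn-2-yloxy)phenyl]ethanone | CC(=O)c1ccc(OC(C)(C)C#C)c(O)c1 | intermediate
11 | 1-[3-(methoxymethoxy)-4-(2-methylbut-3-yn-2-yloxy)phenyl]ethanone | CC(=O)c1ccc(OC(C)(C)C#C)c(OCOC)c1 | intermediate
12 | 1-[8-(methoxymethoxy)-2,2-dimethyl-2H-chromen-6-yl]ethanone | CC(=O)c1cc(OCOC)c2c(c1)C=CC(C)(C)O2 | intermediate
13 | 1-[8-(methoxymethoxy)-2,2-dimethyl-2H-chromen-6-yl]ethenyl trifluoromethanesulfonate | C=C(OS(=O)(=O)C(F)(F)F)c1cc(OCOC)c2c(c1)C=CC(C)(C)O2 | intermediate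
14 | 2-[8-(methoxymethoxy)-2,2-dimethyl-2H-chromen-6-yl]prop-2-enoic acid | C=C(C(=O)O)c1cc(OCOC)c2c(c1)C=CC(C)(C)O2 | intermediate
15 | 3-methoxy-5-(methoxymethoxy)benzyne | COCOC1=CC#CC(OC)=C1 | intermediate
16 | cesium 3-methoxy-5-(methoxymethoxy)-2-{2-[8-(methoxymethoxy)-2,2-dimethyl-2H-chromen-6-yl]prop-2-enoyl}phenolate | C=C(C(=O)c1c(OC)cc(OCOC)cc1[O-])c1cc(OCOC)c2c(c1)C=CC(C)(C)O2.[Cs+] | intermediate
17 | rac-5-methoxy-7-(methoxymethoxy)-3-[8-(methoxymethoxy)-2,2-dimethyl-2H-chromen-6-yl]chroman-4-one | COc1cc(OCOC)cc2c1C(=O)C(c1cc(OCOC)c3c(c1)C=CC(C)(C)O3)CO2 | intermediate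
18 | rac-7-hydroxy-3-(8-hydroxy-2,2-dimethyl-2H-chromen-6-yl)-5-methoxychroman-4-one | COc1cc(O)cc2c1C(=O)C(c1cc(O)c3c(c1)C=CC(C)(C)O3)CO2 | intermediate
19 | rac-7-(tert-butyldimethylsilyloxy)-3-[8-(tert-butyldimethylsilyloxy)-2,2-dimethyl-2H-chromen-6-yl]-5-methoxychroman-4-one | COc1cc(O[Si](C)(C)C(C)(C)C)cc2c1C(=O)C(c1cc(O[Si](C)(C)C(C)(C)C)c3c(c1)C=CC(C)(C)O3)CO2 | intermediate
20 | (3S,4S)-7-(tert-butyldimethylsilyloxy)-3-[8-(tert-butyldimethylsilyloxy)-2,2-dimethyl-2H-chromen-6-yl]-5-methoxychroman-4-ol (3,4-cis) | COc1cc(O[Si](C)(C)C(C)(C)C)cc2c1[C@@H](O)[C@@H](c1cc(O[Si](C)(C)C(C)(C)C)c3c(c1)C=CC(C)(C)O3)CO2 | intermediate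
21 | (3S)-7-(tert-butyldimethylsilyloxy)-3-[8-(tert-butyldimethylsilyloxy)-2,2-dimethyl-2H-chromen-6-yl]-5-methoxychroman-4-one | COc1cc(O[Si](C)(C)C(C)(C)C)cc2c1C(=O)[C@@H](c1cc(O[Si](C)(C)C(C)(C)C)c3c(c1)C=CC(C)(C)O3)CO2 | intermediate
22 | (3S)-7-hydroxy-3-(8-hydroxy-2,2-dimethyl-2H-chromen-6-yl)-5-methoxychroman-4-one | COc1cc(O)cc2c1C(=O)[C@@H](c1cc(O)c3c(c1)C=CC(C)(C)O3)CO2 | target

**Step count and risks**

Total step count: 15. Longest linear sequence: 11 steps (steps 5 to 15, from 8).

Steps most likely to fail:

1. Step 10. The aryl anion may be protonated before the acyl shift, which would stop the cascade at the aryl ester. The electron-rich acrylate may oligomerise at 125 °C, and the product enolate may be arylated by excess aryne. Fallback: the fallback sets out from 7 and returns to the route at 17, using 13 as the partner in place of 14. Aryne generation from 7 with CsF in DMF, insertion into the formamide C=O bond and aqueous hydrolysis should give 2-hydroxy-6-methoxy-4-(methoxymethoxy)benzaldehyde F1, with the same methoxy-controlled regiochemistry. Nozaki–Hiyama–Kishi coupling of F1 with vinyl triflate 13 (CrCl2 in excess, NiCl2 cat., DMF) should give the racemic allylic alcohol 2-{1-hydroxy-2-[8-(methoxymethoxy)-2,2-dimethyl-2H-chromen-6-yl]prop-2-en-1-yl}-3-methoxy-5-(methoxymethoxy)phenol F2. MnO2 in CH2Cl2 should oxidise it to 1-[2-hydroxy-6-methoxy-4-(methoxymethoxy)phenyl]-2-[8-(methoxymethoxy)-2,2-dimethyl-2H-chromen-6-yl]prop-2-en-1-one F3, which should close to 17 by oxa-Michael addition with a trace of Et3N.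

2. Step 13. Hydride transfer to the hindered, electron-rich C4 ketone (peri methoxy group, para silyloxy donor) may be slow, and C3 epimerisation may not keep pace with reduction, which would erode the diastereo- and enantioselectivity of the resolution. Fallback: the fallback sets out from 19 and returns at 21, so step 14 is not needed. Soft enolisation (TMSOTf, Et3N, CH2Cl2, 0 °C) should give the silyl enol ether 7-(tert-butyldimethylsilyloxy)-3-[8-(tert-butyldimethylsilyloxy)-2,2-dimethyl-2H-chromen-6-yl]-5-methoxy-4-(trimethylsilyloxy)-2H-chromene F4. Catalytic enantioselective protonation of F4 with a BINOL-derived N-triflyl thiophosphoramide and phenol as the proton source in toluene, the catalyst antipode being chosen to deliver the S ketone, should give 21.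

3. Step 8. The para-oxygen-stabilised 1-arylvinyl triflate may ionise or hydrolyse back to the ketone during isolation or under the aqueous carbonylation conditions of step 9. Fallback: the fallback sets out from 12 and returns at 14, bypassing 13 and step 9. Condensation with 2,4,6-triisopropylbenzenesulfonyl hydrazide in THF should give N'-{1-[8-(methoxymethoxy)-2,2-dimethyl-2H-chromen-6-yl]ethylidene}-2,4,6-triisopropylbenzenesulfonohydrazide F5. Shapiro reaction of F5 (n-BuLi, 2.2 equiv, THF/TMEDA, −78 → 0 °C) and trapping of the 1-arylvinyllithium with CO2, followed by mildly acidic work-up, should give 14.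

Further compounds
F1 | step 10 | 2-hydroxy-6-methoxy-4-(methoxymethoxy)benzaldehyde | COCOc1cc(O)c(C=O)c(OC)c1
F2 | step 10 | rac-2-{1-hydroxy-2-[8-(methoxymethoxy)-2,2-dimethyl-2H-chromen-6-yl]prop-2-en-1-yl}-3-methoxy-5-(methoxymethoxy)phenol | C=C(C(O)c1c(OC)cc(OCOC)cc1O)c1cc(OCOC)c2c(c1)C=CC(C)(C)O2
F3 | step 10 | 1-[2-hydroxy-6-methoxy-4-(methoxymethoxy)phenyl]-2-[8-(methoxymethoxy)-2,2-dimethyl-2H-chromen-6-yl]prop-2-en-1-one | C=C(C(=O)c1c(OC)cc(OCOC)cc1O)c1cc(OCOC)c2c(c1)C=CC(C)(C)O2
F4 | step 13 | 7-(tert-butyldimethylsilyloxy)-3-[8-(tert-butyldimethylsilyloxy)-2,2-dimethyl-2H-chromen-6-yl]-5-methoxy-4-(trimethylsilyloxy)-2H-chromene | COc1cc(O[Si](C)(C)C(C)(C)C)cc2c1C(O[Si](C)(C)C)=C(c1cc(O[Si](C)(C)C(C)(C)C)c3c(c1)C=CC(C)(C)O3)CO2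
F5 | step 8 | N'-{1-[8-(methoxymethoxy)-2,2-dimethyl-2H-chromen-6-yl]ethylidene}-2,4,6-triisopropylbenzenesulfonohydrazide | CC(=NNS(=O)(=O)c1c(C(C)C)cc(C(C)C)cc1C(C)C)c1cc(OCOC)c2c(c1)C=CC(C)(C)O2
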